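Read zeta at 4.00 h and again at 10.0 h and you find product at 49.3 % and then 49.7 %, a shift of 0.4 percentage points against a scatter of 0.3 points on each reading, so zeta shows no clear movement after the earlier of those readings.

| flask | substrate | reagent | remark | time |
|---|---|---|---|---|
| zeta | 0.60 M | 0.70 equiv (in portions, 4) | run made earlier; portions every 30 min |  |
| flask | 1.2 M | 0.700 equiv (in portions, 4) | the portions of reagent follow each other after 30 min, the first at the start | 4.0 d |

- zeta (time / h: product / %): 0.833: 19.1; 2.00: 43.6; 4.00: 49.3; 10.0: 49.7

(scatter of a reading: 0.3 percentage points)

- the reaction counts as stopped when no species that holds the substrate changes by six tenths of a point or more over the second half of the time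

- which holds at 4.0 d: what has brought the reaction to rest, or that it has not come to rest (it is still moving / the reagent has run out first / all of the substrate has reacted / forward and back rates have come level)
- the product standing at 4.0 d, as a percentage of the substrate charged

The bench rule says that the limiting reagent, here charged at 0.70 equiv, gives that much product per substrate. Zeta stands at 0.710 of that figure, so the rule has already failed there, and if reagent goes nowhere but into product, 29.0 % of it lies unused beside unreacted substrate.

So freeze something else. If substrate and reagent turn into product and back, then with y the fraction of substrate converted, e the equivalents and c the starting substrate, the late zeta reading gives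

K = [product]/([substrate][reagent]) = y/((1−y)(e−y)c) = 8.11 /M

I call this reading the standing quotient, and I assume it stays the same when the concentration changes. The flask has the same equivalents and 2.00 times the concentration, so my own reckoning is

y/((1−y)(e−y)) = Kc = 9.73, so y = 56.6 %

In the flask that reckoning leaves 19.1 % of the reagent, and the 4.0 d allowed is 24.0 times the 4.00 h after which zeta showed no clear movement.

The forecast gives 56.5 % against my 56.6 %, with the ending "forward and back rates have come level", on the ground that “Doubling the concentration favours association”.

The flask gives 56.5 % at 4.0 d, and the ending is forward and back rates have come level, with 19 % of the reagent still there.

    substrate + reagent ⇌ product (K = 8.02 /M, k = 0.0562 /M/min)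

Take the standing quotient 8.11 /M to the neighbour flask with 0.30 M of substrate and the same equivalents. There Kc is 2.43, and the same equation gives y = 41.2 %. That neighbour flask stands at 41.1 % of product after 4.00 d, with 59 % of its substrate still there.

All runs are simulated on assumed constants, noise included.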